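The synthesis rests on one disconnection: the C6–C7 bond, which belongs both to the ten-membered carbocycle (C1–C10) and to the butenolide (O–C6–C7=C11–C12), is cut together with the lactone O–C12 bond. In the forward sense a C7 alkenylchromium, generated from a (Z)-β-iodoenoate, adds to a C6 epoxy aldehyde and the alkoxide lactonises at once, so that one operation closes both rings and sets C6. The precursor is an open chain bearing both epoxides, the Z C2=C3 alkene, silyl ethers at O8 and O14, the C13 acetate, the C6 aldehyde and the C7 iodoenoate; it is built from three alkynes and an allyl Grignard reagent, both epoxidations being run on enynes and the alkyne semireduced last.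

Key step: step 17

Remark: every compound is numbered as a germacranolide (C1–C10 for the chain that becomes the carbocycle; C11, C12, C13 for the lactone α-carbon, carbonyl carbon and acetoxymethyl carbon; C14 for the CH2O group on C10; C15 for the methyl on C4).
Remark: the ProPhenol antipode in step 4 is assumed to be the one that sends the alkynylzinc to the Re face of the aldehyde (8S); its descriptor is not asserted here.

Step 1
Reactants: 1 propargyl alcohol; 2 allylmagnesium bromide
Product: 4 (Z)-2-(iodomethylene)pent-4-en-1-ol, via alkenylmagnesium chelate 3 (not isolated)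
Conditions: 2 (2.5 equiv), CuI (10 mol %), Et2O, −10 °C to rt; then I2, THF, −78 to 0 °C
Reagents that add atoms: iodine, [I][I]
Why: CuI-catalysed anti-carbomagnesiation of the magnesium propargyl alkoxide puts the allyl group on the internal carbon (C10) and magnesium on the terminal carbon (C1) cis to the CH2O group in a five-membered chelate, and iodinolysis with retention should give the Z iodide; no stereocentre is formed.

Step 2
Reactants: 4 (Z)-2-(iodomethylene)pent-4-en-1-ol
Product: 5 (Z)-triethyl{[2-(iodomethylene)pent-4-en-1-yl]oxy}silane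
Conditions: TESCl, imidazole, CH2Cl2, 0 °C
Reagents that add atoms: chlorotriethylsilane, CC[Si](Cl)(CC)CC
Why: Routine silylation of the primary allylic alcohol masks O14 during the aldehyde chemistry and creates no stereocentre.

Step 3
Reactants: 5 (Z)-triethyl{[2-(iodomethylene)pent-4-en-1-yl]oxy}silane
Product: 7 (Z)-4-iodo-3-{[(triethylsilyl)oxy]methyl}but-3-enal, via vicinal diol 6 (not isolated)
Conditions: OsO4 (2 mol %), NaIO4, 2,6-lutidine, 1,4-dioxane–H2O (3:1), rt
Reagents that add atoms: osmium tetroxide (OsO4), O=[Os](=O)(=O)=O; sodium periodate (NaIO4, reoxidant that replenishes the oxygen), [Na+].[O-]I(=O)(=O)=O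
Why: Lemieux–Johnson oxidation, in which OsO4 dihydroxylates the unhindered terminal alkene in preference to the iodine-bearing trisubstituted one and periodate cleaves the diol, 2,6-lutidine keeping the mixture neutral for the silyl ether and the β,γ-unsaturated aldehyde (C8).

Step 4
Reactants: 7 (Z)-4-iodo-3-{[(triethylsilyl)oxy]methyl}but-3-enal; 8 methyl propiolate
Product: 9 methyl (4S,6Z)-4-hydroxy-7-iodo-6-{[(triethylsilyl)oxy]methyl}hept-6-en-2-ynoate
Conditions: Me2Zn, ProPhenol ligand (antipode for Re-face attack), Ph3P=O, toluene, 4 °C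
Reagents that add atoms: none
Why: Zinc–ProPhenol asymmetric alkynylation, in which the alkynylzinc formed from methyl propiolate and Me2Zn adds inside the chiral dizinc pocket to the Re face of the aldehyde and so sets C8 as S, the weakly basic zinc species being unlikely to move the β,γ-alkene into conjugation.

Step 5
Reactants: 9 methyl (4S,6Z)-4-hydroxy-7-iodo-6-{[(triethylsilyl)oxy]methyl}hept-6-en-2-ynoate
Product: 10 methyl (4S,6Z)-7-iodo-4-[(triethylsilyl)oxy]-6-{[(triethylsilyl)oxy]methyl}hept-6-en-2-ynoate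
Conditions: TESOTf, 2,6-lutidine, CH2Cl2, −78 °C
Reagents that add atoms: triethylsilyl trifluoromethanesulfonate, CC[Si](CC)(CC)OS(=O)(=O)C(F)(F)F
Why: Silylation with the silyl triflate and a hindered pyridine protects the propargylic alcohol (O8) without a nucleophilic amine that could add to the ynoate.

Step 6
Reactants: 11 (Z)-3-methylpent-2-en-4-yn-1-ol
Product: 12 (Z)-1-methoxy-4-{[(3-methylpent-2-en-4-yn-1-yl)oxy]methyl}benzene
Conditions: NaH, 4-methoxybenzyl chloride, Bu4NI (cat.), THF, 0 °C to rt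
Reagents that add atoms: 4-methoxybenzyl chloride, COc1ccc(CCl)cc1
Why: Williamson etherification of the allylic alkoxide gives an O6 ether that can later be removed by oxidation without touching silyl ethers or esters.

Step 7
Reactants: 10 methyl (4S,6Z)-7-iodo-4-[(triethylsilyl)oxy]-6-{[(triethylsilyl)oxy]methyl}hept-6-en-2-ynoate; 12 (Z)-1-methoxy-4-{[(3-methylpent-2-en-4-yn-1-yl)oxy]methyl}benzene
Product: 13 methyl (4S,6Z,10Z)-12-[(4-methoxybenzyl)oxy]-10-methyl-4-[(triethylsilyl)oxy]-6-{[(triethylsilyl)oxy]methyl}dodeca-6,10-dien-2,8-diynoate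
Conditions: Pd(PPh3)4 (5 mol %), CuI (10 mol %), iPr2NEt, THF, rt
Reagents that add atoms: none
Why: Sonogashira coupling of the unhindered Z iodoalkene with the terminal enyne forms C1–C2 with retention of the C10=C1 geometry, the internal ynoate being inert to the copper acetylide and to the hindered tertiary amine.

Step 8
Reactants: 13 methyl (4S,6Z,10Z)-12-[(4-methoxybenzyl)oxy]-10-methyl-4-[(triethylsilyl)oxy]-6-{[(triethylsilyl)oxy]methyl}dodeca-6,10-dien-2,8-diynoate
Product: 14 methyl (2Z,4S,6Z,10Z)-2-(hydroxymethyl)-3-iodo-12-[(4-methoxybenzyl)oxy]-10-methyl-4-[(triethylsilyl)oxy]-6-{[(triethylsilyl)oxy]methyl}dodeca-2,6,10-trien-8-ynoate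
Conditions: Et2AlI, CH2Cl2, −78 °C; then HCHO (gas), −78 to −40 °C
Reagents that add atoms: diethylaluminium iodide (Et2AlI), CC[Al](I)CC; formaldehyde, C=O
Why: Iodo-aldol (iodo Morita–Baylis–Hillman type) reaction, in which iodide from aluminium adds to the ynoate β-carbon C7 and the aluminium allenoate is hydroxymethylated at C11 on the side away from iodine, the anti sense known from hydroiodination of ynoates, so that iodine and CO2Me end cis before any epoxide or Z alkene is present.

Step 9
Reactants: 14 methyl (2Z,4S,6Z,10Z)-2-(hydroxymethyl)-3-iodo-12-[(4-methoxybenzyl)oxy]-10-methyl-4-[(triethylsilyl)oxy]-6-{[(triethylsilyl)oxy]methyl}dodeca-2,6,10-trien-8-ynoate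
Product: 15 methyl (2Z,4S,6Z,10Z)-2-(acetoxymethyl)-3-iodo-12-[(4-methoxybenzyl)oxy]-10-methyl-4-[(triethylsilyl)oxy]-6-{[(triethylsilyl)oxy]methyl}dodeca-2,6,10-trien-8-ynoate
Conditions: AcCl, 2,4,6-collidine, CH2Cl2, −78 to 0 °C
Reagents that add atoms: acetyl chloride, CC(Cl)=O
Why: Acylation with acetyl chloride and a hindered pyridine esterifies the primary allylic alcohol (O13) while avoiding nucleophilic amines that could attack the β-iodoenoate.

Step 10
Reactants: 15 methyl (2Z,4S,6Z,10Z)-2-(acetoxymethyl)-3-iodo-12-[(4-methoxybenzyl)oxy]-10-methyl-4-[(triethylsilyl)oxy]-6-{[(triethylsilyl)oxy]methyl}dodeca-2,6,10-trien-8-ynoate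
Product: 16 methyl (2Z,4S,6Z,10Z)-2-(acetoxymethyl)-6-(hydroxymethyl)-3-iodo-12-[(4-methoxybenzyl)oxy]-10-methyl-4-[(triethylsilyl)oxy]dodeca-2,6,10-trien-8-ynoate
Conditions: PPTS (cat.), MeOH–CH2Cl2, 0 °C
Reagents that add atoms: none
Why: Mild acid-catalysed methanolysis should cleave the unhindered primary allylic silyl ether (O14) much faster than the secondary one at O8, which is shielded by the tetrasubstituted iodoalkene, and no epoxide is present yet.

Step 11
Reactants: 16 methyl (2Z,4S,6Z,10Z)-2-(acetoxymethyl)-6-(hydroxymethyl)-3-iodo-12-[(4-methoxybenzyl)oxy]-10-methyl-4-[(triethylsilyl)oxy]dodeca-2,6,10-trien-8-ynoate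
Product: 17 (1R,10S)-1,10-epoxy C14 alcohol (16 with an epoxide across C10–C1)
Conditions: Ti(OiPr)4, L-(+)-diethyl tartrate, t-BuOOH, 4 Å molecular sieves, CH2Cl2, −20 °C
Reagents that add atoms: tert-butyl hydroperoxide, CC(C)(C)OO
Why: Sharpless asymmetric epoxidation, in which the Ti(OiPr)4–L-(+)-tartrate complex bound to the C14 hydroxyl delivers oxygen to the enyne alkene face that makes the hydroxymethyl-bearing carbon S (as in the 2S epoxy alcohols this tartrate gives from simple allylic alcohols), setting 1R,10S and giving a robust alkynyl epoxide.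

Step 12
Reactants: 17 (1R,10S)-1,10-epoxy C14 alcohol
Product: 18 C14 tert-butyldimethylsilyl ether of 17
Conditions: TBSOTf, 2,6-lutidine, CH2Cl2, −78 °C
Reagents that add atoms: tert-butyldimethylsilyl trifluoromethanesulfonate, CC(C)(C)[Si](C)(C)OS(=O)(=O)C(F)(F)F
Why: Low-temperature silylation with the silyl triflate and 2,6-lutidine protects the neopentyl-type primary alcohol without nucleophilic amine or acid that could harm the iodoenoate or the epoxide.

Step 13
Reactants: 18 C14 tert-butyldimethylsilyl ether of 17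
Product: 19 C6 allylic alcohol (18 without the 4-methoxybenzyl group)
Conditions: DDQ, CH2Cl2–pH 7 buffer (Na2HPO4/NaH2PO4), 0 °C
Reagents that add atoms: none
Why: DDQ oxidises the electron-rich benzylic ether to an oxocarbenium ion that water cleaves, a buffered oxidative deprotection that should leave the silyl ethers, the acetate and the alkynyl epoxide alone.

Step 14
Reactants: 19 C6 allylic alcohol
Product: 20 bis-epoxy ynol (19 with a (4R,5S)-epoxide across C4–C5)
Conditions: Ti(OiPr)4, L-(+)-diethyl tartrate, t-BuOOH, 4 Å molecular sieves, CH2Cl2, −20 °C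
Reagents that add atoms: tert-butyl hydroperoxide, CC(C)(C)OO
Why: Second Sharpless asymmetric epoxidation with the same L-(+)-tartrate, in which the C6 hydroxyl directs oxygen to the face that sets 5S and hence 4R, the only other alkene (the tetrasubstituted iodoenoate) having no free allylic hydroxyl.

Step 15
Reactants: 20 bis-epoxy ynol
Product: 21 bis-epoxy (Z)-enol (20 with C2≡C3 reduced to the Z alkene)
Conditions: H2 (1 atm), Pd/CaCO3 poisoned with Pb(OAc)2 (Lindlar catalyst), quinoline, EtOAc, rt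
Reagents that add atoms: none
Why: Lindlar semihydrogenation adds H2 syn to the alkyne, which binds to the Pb-poisoned Pd surface far more strongly than the product alkene, the vinyl epoxides or the hindered iodoenoate, and gives the Z alkene only after both epoxides are in place, so that no dienyl epoxide is ever formed.

Step 16
Reactants: 21 bis-epoxy (Z)-enol
Product: 22 seco-aldehyde (1R,4R,5R,8S,10S), the cyclisation precursor
Conditions: Dess–Martin periodinane, NaHCO3, CH2Cl2, 0 °C to rt
Reagents that add atoms: none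
Why: Buffered Dess–Martin oxidation converts the only free (primary) alcohol into the epoxy aldehyde under neutral conditions that should spare both vinyl epoxides.

Step 17
Reactants: 22 seco-aldehyde (1R,4R,5R,8S,10S)
Product: 24 macrocyclic butenolide (O8 triethylsilyl ether; O14 tert-butyldimethylsilyl ether), via ring-closed C6 chromium alkoxide 23 (not isolated)
Conditions: CrCl2 (15 equiv), NiCl2 (0.15 equiv), degassed DMSO–THF, rt, slow addition to 0.002 M
Reagents that add atoms: none
Why: CrCl2 reduces NiCl2 to zerovalent nickel, which inserts into the C7–I bond and passes the alkenyl group to chromium; the alkenylchromium (trivalent chromium) then adds to the C6 aldehyde. This is a Nozaki–Hiyama–Kishi macrocyclisation combined with the known butenolide-forming coupling of (Z)-β-iodoenoates with aldehydes. The ten-membered carbocycle closes by 10-exo-trig attack of C7 on the C6 carbonyl, and the butenolide closes by 5-exo-trig attack of the C6 chromium alkoxide on the C12 ester, which the retained C7=C11 geometry holds cis to it, with loss of methoxide. C6, the only new stereocentre, is controlled by the neighbouring C5 epoxide carbon: Felkin–Anh addition anti to the C5–O bond gives the 5,6-erythro, 6S carbinol, and the bulky C8 silyl ether should favour the ring conformer that exposes this face. The step needs chemoselectivity for the C–I bond over two vinyl epoxides, the allylic acetate and the acidic lactone γ-hydrogen, which the neutral, non-basic chromium reagent secures, and it needs cyclisation to beat oligomerisation, which high dilution and the turn imposed by the Z alkene and the two epoxides secure.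

Step 18
Reactants: 24 macrocyclic butenolide (O8 triethylsilyl ether; O14 tert-butyldimethylsilyl ether)
Product: 25 C8 alcohol of the macrocyclic butenolide
Conditions: HF·pyridine, pyridine, THF, 0 °C
Reagents that add atoms: none
Why: Buffered HF·pyridine should remove the secondary triethylsilyl ether faster than the more stable tert-butyldimethylsilyl ether on the neopentyl-type C14 oxygen, without base that could deprotonate the butenolide γ-position.

Step 19
Reactants: 25 C8 alcohol of the macrocyclic butenolide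
Product: 26 C8 methacrylate (O14 tert-butyldimethylsilyl ether)
Conditions: methacrylic anhydride, Et3N, DMAP (cat.), CH2Cl2, 0 °C
Reagents that add atoms: methacrylic anhydride, C=C(C)C(=O)OC(=O)C(C)=C
Why: DMAP-catalysed acylation of the only free hydroxyl (secondary, allylic) with methacrylic anhydride installs the ester with retention at C8.

Step 20
Reactants: 26 C8 methacrylate (O14 tert-butyldimethylsilyl ether)
Product: 27 target, (1R,4R,5S,6S,8S,10S)-13-acetoxy-1,10:4,5-diepoxy-14-hydroxy-8-(methacryloyloxy)germacra-2Z,7(11)-dien-12,6-olide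
Conditions: TBAF, AcOH (1:1), THF, 0 °C to rt
Reagents that add atoms: none
Why: Acetic-acid-buffered fluoride cleaves the remaining silyl ether under near-neutral conditions that should tolerate the two esters, the lactone and the vinyl epoxides.

Compound list

1 | propargyl alcohol (prop-2-yn-1-ol) | C#CCO | starting material
2 | allylmagnesium bromide | C=CC[Mg]Br | starting material
3 | alkenylmagnesium chelate, 4-allyl-2,5-dihydro-1,2-oxamagnesole (Mg on C1 cis to the CH2O group; not isolated) | C=CCC1=C[Mg]OC1 | intermediate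
4 | (Z)-2-(iodomethylene)pent-4-en-1-ol | C=CC/C(CO)=C/I | intermediate
5 | (Z)-triethyl{[2-(iodomethylene)pent-4-en-1-yl]oxy}silane | C=CC/C(CO[Si](CC)(CC)CC)=C/I | intermediate
6 | (Z)-5-iodo-4-{[(triethylsilyl)oxy]methyl}pent-4-ene-1,2-diol (both C2 epimers; not isolated) | OCC(O)C/C(CO[Si](CC)(CC)CC)=C/I | intermediate
7 | (Z)-4-iodo-3-{[(triethylsilyl)oxy]methyl}but-3-enal | O=CC/C(CO[Si](CC)(CC)CC)=C/I | intermediate
8 | methyl propiolate | C#CC(=O)OC | starting material
9 | methyl (4S,6Z)-4-hydroxy-7-iodo-6-{[(triethylsilyl)oxy]methyl}hept-6-en-2-ynoate | O[C@@H](C/C(CO[Si](CC)(CC)CC)=C/I)C#CC(=O)OC | intermediate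
10 | methyl (4S,6Z)-7-iodo-4-[(triethylsilyl)oxy]-6-{[(triethylsilyl)oxy]methyl}hept-6-en-2-ynoate | CC[Si](CC)(CC)O[C@@H](C/C(CO[Si](CC)(CC)CC)=C/I)C#CC(=O)OC | intermediate
11 | (Z)-3-methylpent-2-en-4-yn-1-ol | C#C/C(C)=C\CO | starting material
12 | (Z)-1-methoxy-4-{[(3-methylpent-2-en-4-yn-1-yl)oxy]methyl}benzene | C#C/C(C)=C\COCc1ccc(OC)cc1 | intermediate
13 | methyl (4S,6Z,10Z)-12-[(4-methoxybenzyl)oxy]-10-methyl-4-[(triethylsilyl)oxy]-6-{[(triethylsilyl)oxy]methyl}dodeca-6,10-dien-2,8-diynoate | CC[Si](CC)(CC)O[C@@H](C/C(CO[Si](CC)(CC)CC)=C/C#C/C(C)=C\COCc1ccc(OC)cc1)C#CC(=O)OC | intermediate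
14 | methyl (2Z,4S,6Z,10Z)-2-(hydroxymethyl)-3-iodo-12-[(4-methoxybenzyl)oxy]-10-methyl-4-[(triethylsilyl)oxy]-6-{[(triethylsilyl)oxy]methyl}dodeca-2,6,10-trien-8-ynoate | CC[Si](CC)(CC)O[C@@H](C/C(CO[Si](CC)(CC)CC)=C/C#C/C(C)=C\COCc1ccc(OC)cc1)/C(I)=C(\CO)C(=O)OC | intermediate
15 | methyl (2Z,4S,6Z,10Z)-2-(acetoxymethyl)-3-iodo-12-[(4-methoxybenzyl)oxy]-10-methyl-4-[(triethylsilyl)oxy]-6-{[(triethylsilyl)oxy]methyl}dodeca-2,6,10-trien-8-ynoate | CC[Si](CC)(CC)O[C@@H](C/C(CO[Si](CC)(CC)CC)=C/C#C/C(C)=C\COCc1ccc(OC)cc1)/C(I)=C(\COC(C)=O)C(=O)OC | intermediate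
16 | methyl (2Z,4S,6Z,10Z)-2-(acetoxymethyl)-6-(hydroxymethyl)-3-iodo-12-[(4-methoxybenzyl)oxy]-10-methyl-4-[(triethylsilyl)oxy]dodeca-2,6,10-trien-8-ynoate | CC[Si](CC)(CC)O[C@@H](C/C(CO)=C/C#C/C(C)=C\COCc1ccc(OC)cc1)/C(I)=C(\COC(C)=O)C(=O)OC | intermediate
17 | methyl (2Z,4S)-2-(acetoxymethyl)-5-[(2S,3R)-2-(hydroxymethyl)-3-{(3Z)-5-[(4-methoxybenzyl)oxy]-3-methylpent-3-en-1-yn-1-yl}oxiran-2-yl]-3-iodo-4-[(triethylsilyl)oxy]pent-2-enoate | CC[Si](CC)(CC)O[C@@H](C[C@@]1(CO)O[C@@H]1C#C/C(C)=C\COCc3ccc(OC)cc3)/C(I)=C(\COC(C)=O)C(=O)OC | intermediate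
18 | methyl (2Z,4S)-2-(acetoxymethyl)-5-[(2S,3R)-2-{[(tert-butyldimethylsilyl)oxy]methyl}-3-{(3Z)-5-[(4-methoxybenzyl)oxy]-3-methylpent-3-en-1-yn-1-yl}oxiran-2-yl]-3-iodo-4-[(triethylsilyl)oxy]pent-2-enoate | CC[Si](CC)(CC)O[C@@H](C[C@@]1(CO[Si](C)(C)C(C)(C)C)O[C@@H]1C#C/C(C)=C\COCc3ccc(OC)cc3)/C(I)=C(\COC(C)=O)C(=O)OC | intermediate
19 | methyl (2Z,4S)-2-(acetoxymethyl)-5-[(2S,3R)-2-{[(tert-butyldimethylsilyl)oxy]methyl}-3-[(3Z)-5-hydroxy-3-methylpent-3-en-1-yn-1-yl]oxiran-2-yl]-3-iodo-4-[(triethylsilyl)oxy]pent-2-enoate | CC[Si](CC)(CC)O[C@@H](C[C@@]1(CO[Si](C)(C)C(C)(C)C)O[C@@H]1C#C/C(C)=C\CO)/C(I)=C(\COC(C)=O)C(=O)OC | intermediate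
20 | methyl (2Z,4S)-2-(acetoxymethyl)-5-[(2S,3R)-2-{[(tert-butyldimethylsilyl)oxy]methyl}-3-{[(2R,3S)-3-(hydroxymethyl)-2-methyloxiran-2-yl]ethynyl}oxiran-2-yl]-3-iodo-4-[(triethylsilyl)oxy]pent-2-enoate | CC[Si](CC)(CC)O[C@@H](C[C@@]1(CO[Si](C)(C)C(C)(C)C)O[C@@H]1C#C[C@@]2(C)O[C@H]2CO)/C(I)=C(\COC(C)=O)C(=O)OC | intermediate
21 | methyl (2Z,4S)-2-(acetoxymethyl)-5-[(2S,3R)-2-{[(tert-butyldimethylsilyl)oxy]methyl}-3-{(Z)-2-[(2R,3S)-3-(hydroxymethyl)-2-methyloxiran-2-yl]ethenyl}oxiran-2-yl]-3-iodo-4-[(triethylsilyl)oxy]pent-2-enoate | CC[Si](CC)(CC)O[C@@H](C[C@@]1(CO[Si](C)(C)C(C)(C)C)O[C@@H]1/C=C\[C@@]2(C)O[C@H]2CO)/C(I)=C(\COC(C)=O)C(=O)OC | intermediate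
22 | methyl (2Z,4S)-2-(acetoxymethyl)-5-[(2S,3R)-2-{[(tert-butyldimethylsilyl)oxy]methyl}-3-{(Z)-2-[(2R,3R)-3-formyl-2-methyloxiran-2-yl]ethenyl}oxiran-2-yl]-3-iodo-4-[(triethylsilyl)oxy]pent-2-enoate (cyclisation precursor) | CC[Si](CC)(CC)O[C@@H](C[C@@]2(CO[Si](C)(C)C(C)(C)C)O[C@@H]2/C=C\[C@@]2(C)O[C@H]2C=O)/C(I)=C(\COC(C)=O)C(=O)OC | intermediate
23 | methyl (1R,4R,5S,6S,8S,10S)-13-acetoxy-14-[(tert-butyldimethylsilyl)oxy]-1,10:4,5-diepoxy-6-hydroxy-8-[(triethylsilyl)oxy]germacra-2Z,7(11)-dien-12-oate, present as its C6 chromium alkoxide (not isolated) | CC[Si](CC)(CC)O[C@H]1C[C@@]2(CO[Si](C)(C)C(C)(C)C)O[C@@H]2/C=C\[C@@]2(C)O[C@H]2[C@@H](O)/C1=C(/COC(C)=O)C(=O)OC | intermediate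
24 | (1R,4R,5S,6S,8S,10S)-13-acetoxy-14-[(tert-butyldimethylsilyl)oxy]-1,10:4,5-diepoxy-8-[(triethylsilyl)oxy]germacra-2Z,7(11)-dien-12,6-olide | CC[Si](CC)(CC)O[C@H]1C[C@@]2(CO[Si](C)(C)C(C)(C)C)O[C@@H]2/C=C\[C@@]2(C)O[C@H]2[C@H]2OC(=O)C(COC(C)=O)=C12 | intermediate
25 | (1R,4R,5S,6S,8S,10S)-13-acetoxy-14-[(tert-butyldimethylsilyl)oxy]-1,10:4,5-diepoxy-8-hydroxygermacra-2Z,7(11)-dien-12,6-olide | O[C@H]1C[C@@]2(CO[Si](C)(C)C(C)(C)C)O[C@@H]2/C=C\[C@@]2(C)O[C@H]2[C@H]2OC(=O)C(COC(C)=O)=C12 | intermediate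
26 | (1R,4R,5S,6S,8S,10S)-13-acetoxy-14-[(tert-butyldimethylsilyl)oxy]-1,10:4,5-diepoxy-8-(methacryloyloxy)germacra-2Z,7(11)-dien-12,6-olide | C=C(C)C(=O)O[C@H]1C[C@@]2(CO[Si](C)(C)C(C)(C)C)O[C@@H]2/C=C\[C@@]2(C)O[C@H]2[C@H]2OC(=O)C(COC(C)=O)=C12 | intermediate
27 | (1R,4R,5S,6S,8S,10S)-13-acetoxy-1,10:4,5-diepoxy-14-hydroxy-8-(methacryloyloxy)germacra-2Z,7(11)-dien-12,6-olide (CNP0207684.1) | C=C(C)C(=O)O[C@H]1C[C@@]2(CO)O[C@@H]2/C=C\[C@@]2(C)O[C@H]2[C@H]2OC(=O)C(COC(C)=O)=C12 | target

Total step count: 20. Longest linear sequence: 19 steps (steps 1–5 and 7–20; step 6 prepares the second coupling partner).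

Steps most likely to fail

Step 17 (ring closure). The strained ten-membered ring may close more slowly than intermolecular addition or plain reduction of the C–I bond, and the aldehyde may be attacked on the wrong face if the bulky C8 silyl ether sits badly. Fallback: starting from 22, the triethylsilyl group is removed first (HF·pyridine, pyridine, THF, 0 °C) to give the C8-hydroxy seco-aldehyde F1. Under the same CrCl2/NiCl2 high-dilution conditions the free hydroxyl becomes a chromium alkoxide next to C7, which changes the conformational bias and holds the metal close to the reacting carbon. The ring-closed diol ester F2 (not isolated) should lactonise to 25, where the route is rejoined at step 19.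

Step 15 (semihydrogenation). Hydrogenolysis of the vinylic C–I bond, over-reduction of the new Z alkene or hydrogenolytic opening of the vinyl epoxides may compete on the metal surface. Fallback: from 20 the alkyne is reduced without any metal by diimide generated from 2-nitrobenzenesulfonyl hydrazide and Et3N (THF–iPrOH, rt). Concerted syn transfer of H2 cannot insert into a C–I bond, and the hindered cis alkene formed should be reduced further only slowly. 21 is reached directly and no new compound arises (F0).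

Step 8 (iodo-aldol). Iodide addition to the hindered internal ynoate may stall, the alkene geometry may equilibrate on long exposure, and the Lewis acid may attack the benzylic ether. Fallback: the same iodo-aldol is run one stage earlier on 10, which carries only silyl ethers and tolerates more forcing conditions, to give methyl (2Z,4S,6Z)-2-(hydroxymethyl)-3,7-diiodo-4-[(triethylsilyl)oxy]-6-{[(triethylsilyl)oxy]methyl}hepta-2,6-dienoate F3. Acetylation (AcCl, 2,4,6-collidine) gives the corresponding acetate F4. Then 12 is coupled selectively at the unhindered C1–I bond (Pd(PPh3)4, CuI, iPr2NEt, THF, 0 °C), the tetrasubstituted C7–I bond being slower in oxidative addition, which returns to 15.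

Further compounds

F1 | step 17 | C8-hydroxy seco-aldehyde (22 without the triethylsilyl group) | O[C@@H](C[C@@]2(CO[Si](C)(C)C(C)(C)C)O[C@@H]2/C=C\[C@@]2(C)O[C@H]2C=O)/C(I)=C(\COC(C)=O)C(=O)OC
F2 | step 17 | methyl (1R,4R,5S,6S,8S,10S)-13-acetoxy-14-[(tert-butyldimethylsilyl)oxy]-1,10:4,5-diepoxy-6,8-dihydroxygermacra-2Z,7(11)-dien-12-oate, as its chromium alkoxide (not isolated) | O[C@H]1C[C@@]2(CO[Si](C)(C)C(C)(C)C)O[C@@H]2/C=C\[C@@]2(C)O[C@H]2[C@@H](O)/C1=C(/COC(C)=O)C(=O)OC
F0 | step 15 | none | none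
F3 | step 8 | methyl (2Z,4S,6Z)-2-(hydroxymethyl)-3,7-diiodo-4-[(triethylsilyl)oxy]-6-{[(triethylsilyl)oxy]methyl}hepta-2,6-dienoate | CC[Si](CC)(CC)O[C@@H](C/C(CO[Si](CC)(CC)CC)=C/I)/C(I)=C(\CO)C(=O)OC
F4 | step 8 | methyl (2Z,4S,6Z)-2-(acetoxymethyl)-3,7-diiodo-4-[(triethylsilyl)oxy]-6-{[(triethylsilyl)oxy]methyl}hepta-2,6-dienoate | CC[Si](CC)(CC)O[C@@H](C/C(CO[Si](CC)(CC)CC)=C/I)/C(I)=C(\COC(C)=O)C(=O)OC
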